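**Plan**

- Retrosynthesis, with the chain numbered C1 (carbinol carbon on ring B) to C14 (benzylic CH2 on ring A): first the three O–Si bonds and the C1–H bond (back to the macrocyclic aryl ketone), then the C4–C5 bond of the 22-membered ring, then ring A–C14, then the diaryl ether C–O bond on ring A, and in the chain C6–C7.
- Enabling feature: the C1 oxygen on the benzylic carbon of ring B lies 1,4 to C4. At the ketone level C2, C3 and C4 can be stored as a cyclopropane conjugated to the ring-B aryl ketone, and its strained C2–C4 bond opens under nickel so that C4 bonds to the primary bromide at C5 of the chain on ring A.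
- Forward order: rings A and B are joined first as the diaryl ether, the methyl ethers are exchanged for TIPS, the cyclopropyl ketone is built on ring B, the C5–C14 chain is attached to ring A, the macrocycle is closed at C4–C5, and the ketone is reduced before desilylation.
- Stereochemistry: E-C8=C9 comes from the chair transition state of a Johnson–Claisen rearrangement; (R)-C1 comes from CBS reduction of the macrocyclic aryl ketone with the (S)-oxazaborolidine.

Key step: step 11

Remark: C1 of the target is (R) by CIP (O > aryl > CH2 > H); compounds 1, 2, 6, 9, 10 and 13 are taken as catalogue chemicals.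

**Route**

Step 1
Reactants: 1 syringaldehyde (4-hydroxy-3,5-dimethoxybenzaldehyde); 2 (3-bromo-5-methoxyphenyl)boronic acid
Product: 3 4-(3-bromo-5-methoxyphenoxy)-3,5-dimethoxybenzaldehyde
Conditions: Cu(OAc)2 (2 equiv), pyridine (5 equiv), 4 Å MS, CH2Cl2, rt, open to dry air
Reagents that add atoms: none
Why: Chan–Lam–Evans oxidative C–O coupling, in which the phenoxide of 1 and the aryl group of 2 meet on copper and reductive elimination from trivalent copper forms the diaryl ether at room temperature, a mode that accepts acidic 2,6-disubstituted phenols and leaves the aryl bromide untouched.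

Step 2
Reactants: 3 4-(3-bromo-5-methoxyphenoxy)-3,5-dimethoxybenzaldehyde
Product: 4 4-(3-bromo-5-hydroxyphenoxy)-3,5-dihydroxybenzaldehyde
Conditions: BBr3 (5 equiv), CH2Cl2, −78 °C → rt; then H2O
Reagents that add atoms: none
Why: Lewis-acid ether cleavage, in which BBr3 binds each methoxy oxygen and bromide removes the methyl group by SN2 attack, while the diaryl ether (no sp3 carbon on oxygen), the aryl bromide and the aldehyde should survive.

Step 3
Reactants: 4 4-(3-bromo-5-hydroxyphenoxy)-3,5-dihydroxybenzaldehyde
Product: 5 4-[3-bromo-5-(triisopropylsilyloxy)phenoxy]-3,5-bis(triisopropylsilyloxy)benzaldehyde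
Conditions: TIPSCl (3.6 equiv), imidazole (8 equiv), DMF, rt → 40 °C
Reagents that add atoms: triisopropylsilyl chloride, CC(C)[Si](Cl)(C(C)C)C(C)C
Why: Imidazole-promoted O-silylation of the three phenols, with TIPS chosen because aryl TIPS ethers should tolerate the Grignard, phosphate-base and reductive nickel steps and can be removed together by fluoride at the end.

Step 4
Reactants: 5 4-[3-bromo-5-(triisopropylsilyloxy)phenoxy]-3,5-bis(triisopropylsilyloxy)benzaldehyde; 6 cyclopropylmagnesium bromide
Product: 7 rac-{4-[3-bromo-5-(triisopropylsilyloxy)phenoxy]-3,5-bis(triisopropylsilyloxy)phenyl}(cyclopropyl)methanol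
Conditions: THF, −78 → 0 °C; then H2O
Reagents that add atoms: none
Why: Grignard 1,2-addition to the aldehyde at low temperature, where the aryl bromide and silyl ethers are inert, gives a racemic carbinol whose stereocentre is erased in step 5.

Step 5
Reactants: 7 rac-{4-[3-bromo-5-(triisopropylsilyloxy)phenoxy]-3,5-bis(triisopropylsilyloxy)phenyl}(cyclopropyl)methanol
Product: 8 {4-[3-bromo-5-(triisopropylsilyloxy)phenoxy]-3,5-bis(triisopropylsilyloxy)phenyl}(cyclopropyl)methanone
Conditions: Dess–Martin periodinane (1.3 equiv), CH2Cl2, 0 °C → rt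
Reagents that add atoms: none
Why: Dess–Martin oxidation of the benzylic cyclopropylcarbinol under near-neutral conditions should give the aryl cyclopropyl ketone without cyclopropylcarbinyl cation rearrangement.

Step 6
Reactants: 9 5-bromopent-1-ene; 10 acrolein
Product: 12 rac-octa-1,7-dien-3-ol, via pent-4-enylmagnesium bromide 11 (not isolated)
Conditions: Mg turnings, THF, rt → reflux; then 10, −78 → 0 °C; then H2O
Reagents that add atoms: none
Why: Grignard formation followed by 1,2-addition to acrolein, which primary Grignard reagents prefer over conjugate addition in the absence of copper, gives the allylic alcohol whose racemic centre is consumed in step 7.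

Step 7
Reactants: 12 rac-octa-1,7-dien-3-ol; 13 triethyl orthoacetate
Product: 16 ethyl (E)-deca-4,9-dienoate, via mixed orthoester 14 (not isolated), via ketene acetal 15 (not isolated)
Conditions: EtCO2H (5 mol%), neat 13 (6 equiv), 140 °C, EtOH distilled off
Reagents that add atoms: none
Why: Johnson–Claisen rearrangement, in which acid-catalysed exchange and loss of ethanol give ketene acetal 15 and its [3,3]-sigmatropic shift through a chair transition state with the pentenyl group equatorial should set the new disubstituted alkene with high E selectivity.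

Step 8
Reactants: 16 ethyl (E)-deca-4,9-dienoate
Product: 17 (E)-deca-4,9-dien-1-ol
Conditions: LiAlH4 (1.0 equiv), Et2O, 0 °C; then H2O, aq NaOH
Reagents that add atoms: none
Why: Hydride reduction of the ester to the primary alcohol, which leaves both isolated alkenes and the E geometry untouched.

Step 9
Reactants: 17 (E)-deca-4,9-dien-1-ol
Product: 18 (E)-10-bromodeca-1,6-diene
Conditions: CBr4 (1.3 equiv), PPh3 (1.4 equiv), CH2Cl2, 0 °C
Reagents that add atoms: carbon tetrabromide, BrC(Br)(Br)Br
Why: Appel bromination, an SN2 displacement of the alkoxyphosphonium ion by bromide at a primary carbon, which does not affect the alkenes.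

Step 10
Reactants: 18 (E)-10-bromodeca-1,6-diene; 8 {4-[3-bromo-5-(triisopropylsilyloxy)phenoxy]-3,5-bis(triisopropylsilyloxy)phenyl}(cyclopropyl)methanone
Product: 20 {4-[3-((E)-10-bromodec-6-en-1-yl)-5-(triisopropylsilyloxy)phenoxy]-3,5-bis(triisopropylsilyloxy)phenyl}(cyclopropyl)methanone, via alkylborane 19 (not isolated)
Conditions: 18 (1.3 equiv), 9-BBN (1.25 equiv), THF, 0 °C → rt; then 8, Pd(dppf)Cl2·CH2Cl2 (5 mol%), K3PO4 (3 equiv, 3 M aq), DMF, 45 °C
Reagents that add atoms: none
Why: Hydroboration/B-alkyl Suzuki–Miyaura coupling, in which 9-BBN selects the monosubstituted alkene of 18 over the internal E-alkene and places boron on the terminal carbon, and zerovalent palladium inserts into the aryl C–Br bond of 8 far faster than into the primary alkyl C–Br bond.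

Step 11
Reactants: 20 {4-[3-((E)-10-bromodec-6-en-1-yl)-5-(triisopropylsilyloxy)phenoxy]-3,5-bis(triisopropylsilyloxy)phenyl}(cyclopropyl)methanone
Product: 22 macrocyclic ketone (22-membered diaryl ether ring; C1=O on ring B; C2–C7 six CH2; E-C8=C9; C10–C14 five CH2 to ring A; three phenols as TIPS ethers), via zinc bromide enolate 21 (not isolated)
Conditions: NiBr2·dme (30 mol%), 4,4'-di-tert-butyl-2,2'-bipyridine (36 mol%), Zn dust (4 equiv), DMA, 45 °C, 20 added by syringe pump over 16 h (final 3 mM); then H2O
Reagents that add atoms: none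
Why: Proposed new method: zerovalent nickel (from NiBr2·dme, the bipyridine and Zn) should insert, with carbonyl assistance, into the conjugation-weakened C2–C4 bond of the aryl cyclopropyl ketone to give a six-membered oxa-nickelacycle, while halogen abstraction from the tethered primary bromide by monovalent nickel gives the C5 radical; radical capture at nickel and C(sp3)–C(sp3) reductive elimination from trivalent nickel would form C4–C5 and release enolate 21, which is protonated at C2 on work-up. The closest known reaction type is the intermolecular nickel-catalysed reductive ring-opening γ-alkylation of aryl cyclopropyl ketones with unactivated primary alkyl bromides; running it between the two ends of one molecule to close a large ring is the untested part. The 22-membered ring closes in an endo sense with respect to the cleaved cyclopropane bond (C2 and C4 both become ring members), through a nickela-macrocycle that contracts on reductive elimination. No stereocentre is formed, and the E-C8=C9 alkene is a spectator because the C5 radical is a pent-4-enyl radical whose only cyclisation modes onto it (4-exo, 5-endo) are slow. The selectivities needed are ring closure over oligomerisation and C–C coupling over simple reduction of either terminus; slow addition at millimolar concentration, the equivalence of the two cyclopropane CH2 groups (no regiochemical choice), the absence of any aryl halide, and the bent meta/para diaryl ether hinge that turns both chain ends toward each other should secure them.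

Step 12
Reactants: 22 macrocyclic ketone
Product: 23 (R)-configured macrocyclic benzylic alcohol (tris-O-TIPS ether of the target)
Conditions: (S)-2-methyl-CBS-oxazaborolidine (0.3 equiv), catecholborane (2 equiv), toluene, −78 → −40 °C; then MeOH, pH 7 buffer
Reagents that add atoms: none
Why: Corey–Bakshi–Shibata reduction, in which the (S)-oxazaborolidine binds the ketone with the aryl group (large) away from the catalyst and the ring CH2 (small) towards it and delivers hydride from nitrogen-bound catecholborane to the Si face of the carbonyl (O > aryl > C2) to give the (R)-carbinol, while catecholborane at low temperature does not hydroborate the alkene.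

Step 13
Reactants: 23 (R)-configured macrocyclic benzylic alcohol (tris-O-TIPS ether of the target)
Product: 24 target
Conditions: TBAF (3.6 equiv), AcOH (3.6 equiv), THF, 0 °C → rt, argon
Reagents that add atoms: none
Why: Fluoride-induced cleavage of the three aryl silyl ethers driven by the Si–F bond, buffered with AcOH to protect the electron-rich triphenol, with the benzylic alcohol safe because the freed hydroxyls are meta to the carbinol carbon and no quinone-methide pathway is open.

**Compound list**

1 | syringaldehyde (4-hydroxy-3,5-dimethoxybenzaldehyde) | COc1cc(C=O)cc(OC)c1O | starting material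
2 | (3-bromo-5-methoxyphenyl)boronic acid | COc1cc(Br)cc(B(O)O)c1 | starting material
3 | 4-(3-bromo-5-methoxyphenoxy)-3,5-dimethoxybenzaldehyde | COc1cc(Br)cc(Oc2c(OC)cc(C=O)cc2OC)c1 | intermediate
4 | 4-(3-bromo-5-hydroxyphenoxy)-3,5-dihydroxybenzaldehyde | Oc1cc(Br)cc(Oc2c(O)cc(C=O)cc2O)c1 | intermediate
5 | 4-[3-bromo-5-(triisopropylsilyloxy)phenoxy]-3,5-bis(triisopropylsilyloxy)benzaldehyde | CC(C)[Si](C(C)C)(C(C)C)Oc1cc(Br)cc(Oc2c(O[Si](C(C)C)(C(C)C)C(C)C)cc(C=O)cc2O[Si](C(C)C)(C(C)C)C(C)C)c1 | intermediate
6 | cyclopropylmagnesium bromide | Br[Mg]C1CC1 | starting material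
7 | rac-{4-[3-bromo-5-(triisopropylsilyloxy)phenoxy]-3,5-bis(triisopropylsilyloxy)phenyl}(cyclopropyl)methanol | CC(C)[Si](C(C)C)(C(C)C)Oc1cc(Br)cc(Oc2c(O[Si](C(C)C)(C(C)C)C(C)C)cc(C(O)C3CC3)cc2O[Si](C(C)C)(C(C)C)C(C)C)c1 | intermediate
8 | {4-[3-bromo-5-(triisopropylsilyloxy)phenoxy]-3,5-bis(triisopropylsilyloxy)phenyl}(cyclopropyl)methanone | CC(C)[Si](C(C)C)(C(C)C)Oc1cc(Br)cc(Oc2c(O[Si](C(C)C)(C(C)C)C(C)C)cc(C(=O)C3CC3)cc2O[Si](C(C)C)(C(C)C)C(C)C)c1 | intermediate
9 | 5-bromopent-1-ene | BrCCCC=C | starting material
10 | acrolein (prop-2-enal) | C=CC=O | starting material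
11 | pent-4-enylmagnesium bromide | C=CCCC[Mg]Br | intermediate
12 | rac-octa-1,7-dien-3-ol | C=CCCCC(O)C=C | intermediate
13 | triethyl orthoacetate | CC(OCC)(OCC)OCC | starting material
14 | 3-(1,1-diethoxyethoxy)octa-1,7-diene (mixed orthoester) | CCOC(C)(OCC)OC(C=C)CCCC=C | intermediate
15 | 3-[(1-ethoxyethenyl)oxy]octa-1,7-diene (ketene acetal) | C=C(OCC)OC(C=C)CCCC=C | intermediate
16 | ethyl (E)-deca-4,9-dienoate | CCOC(=O)CC/C=C/CCCC=C | intermediate
17 | (E)-deca-4,9-dien-1-ol | OCCC/C=C/CCCC=C | intermediate
18 | (E)-10-bromodeca-1,6-diene | BrCCC/C=C/CCCC=C | intermediate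
19 | 9-[(E)-10-bromodec-6-en-1-yl]-9-borabicyclo[3.3.1]nonane | BrCCC/C=C/CCCCCB1C2CCCC1CCC2 | intermediate
20 | {4-[3-((E)-10-bromodec-6-en-1-yl)-5-(triisopropylsilyloxy)phenoxy]-3,5-bis(triisopropylsilyloxy)phenyl}(cyclopropyl)methanone | CC(C)[Si](C(C)C)(C(C)C)Oc1cc(CCCCC/C=C/CCCBr)cc(Oc2c(O[Si](C(C)C)(C(C)C)C(C)C)cc(C(=O)C3CC3)cc2O[Si](C(C)C)(C(C)C)C(C)C)c1 | intermediate
21 | zinc bromide (Z)-enolate of macrocyclic ketone 22 (C1=C2 enolate, O–ZnBr on C1) | CC(C)[Si](C(C)C)(C(C)C)Oc1cc2cc(c1)Oc1c(O[Si](C(C)C)(C(C)C)C(C)C)cc(cc1O[Si](C(C)C)(C(C)C)C(C)C)/C(O[Zn]Br)=C/CCCCC/C=C/CCCCC2 | intermediate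
22 | macrocyclic ketone: 22-membered diaryl ether ring, C1=O on ring B, E-C8=C9, tris-O-TIPS | CC(C)[Si](C(C)C)(C(C)C)Oc1cc2cc(c1)Oc1c(O[Si](C(C)C)(C(C)C)C(C)C)cc(cc1O[Si](C(C)C)(C(C)C)C(C)C)C(=O)CCCCCC/C=C/CCCCC2 | intermediate
23 | (R)-macrocyclic benzylic alcohol, tris-O-TIPS ether of the target | CC(C)[Si](C(C)C)(C(C)C)Oc1cc2cc(c1)Oc1c(O[Si](C(C)C)(C(C)C)C(C)C)cc(cc1O[Si](C(C)C)(C(C)C)C(C)C)[C@H](O)CCCCCC/C=C/CCCCC2 | intermediate
24 | target | Oc1cc2cc(c1)Oc1c(O)cc(cc1O)[C@H](O)CCCCCC/C=C/CCCCC2 | target

**Step count and risks**

Total step count: 13. Longest linear sequence: 9 steps (steps 1–5 and 10–13, from 1).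

Steps most likely to fail:

1. Step 11 (Proposed new method). Ring closure may lose out to intermolecular coupling (oligomers) or to premature reduction of the nickelacycle or of the bromide, which would give open-chain propyl ketone or des-bromo material. The fallback makes the C4–C5 bond in the precedented intermolecular mode and closes the ring by metathesis instead. It sets out from 8: mono-hydroboration of hepta-1,6-diene (used in excess) with 9-BBN would give 9-(hept-6-en-1-yl)-9-borabicyclo[3.3.1]nonane F1, and its Suzuki coupling with 8 under the conditions of step 10 would give {4-[3-(hept-6-en-1-yl)-5-(triisopropylsilyloxy)phenoxy]-3,5-bis(triisopropylsilyloxy)phenyl}(cyclopropyl)methanone F2. Nickel-catalysed reductive ring-opening alkylation of F2 with 5-bromopent-1-ene 9 (NiBr2·dme, bipyridine ligand, Zn, DMA, at normal concentration) would give, through the zinc bromide enolate F3, 1-{4-[3-(hept-6-en-1-yl)-5-(triisopropylsilyloxy)phenoxy]-3,5-bis(triisopropylsilyloxy)phenyl}non-8-en-1-one F4. Ring-closing metathesis of F4 with the second-generation Grubbs catalyst RuCl2(H2IMes)(PCy3)(=CHPh) at high dilution would close the 22-membered ring at C8=C9 and come back to the route at 22. The cost is alkene geometry: E should predominate in an unstrained ring of this size, but the Z isomer would have to be removed on AgNO3-impregnated silica.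

2. Step 1. The hindered, acidic phenol of 1 may exchange onto copper too slowly, so that protodeboronation and homocoupling consume 2. The fallback changes the electrophile and the mechanism to a copper-catalysed Ullmann etherification of an aryl halide. It sets out from 1, which would be heated with an excess (3 equiv) of 1,3-dibromo-5-methoxybenzene, CuI (10 mol%), picolinic acid (20 mol%) and K3PO4 in DMSO at 90 °C; the excess of the symmetrical dibromide suppresses double arylation, and the sequence comes back to the route at 3.

3. Step 10. The aqueous phosphate may strip aryl silyl ethers, and the primary C–Br bond may undergo competing oxidative addition or substitution. The fallback is a base-free Negishi coupling. It sets out from alkylborane 19: iodinolysis (I2, NaOMe, MeOH, 0 °C) would give (E)-1-bromo-10-iododec-4-ene F5, and Zn dust/LiCl in THF at 25 °C should insert into the C–I bond in preference to the C–Br bond to give [(E)-10-bromodec-6-en-1-yl]zinc iodide F6. Coupling of F6 with 8 (Pd(OAc)2, SPhos, THF, rt) would come back to the route at 20.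

**Further compounds**

F1 | step 11 | 9-(hept-6-en-1-yl)-9-borabicyclo[3.3.1]nonane | C=CCCCCCB1C2CCCC1CCC2
F2 | step 11 | {4-[3-(hept-6-en-1-yl)-5-(triisopropylsilyloxy)phenoxy]-3,5-bis(triisopropylsilyloxy)phenyl}(cyclopropyl)methanone | CC(C)[Si](C(C)C)(C(C)C)Oc1cc(CCCCCC=C)cc(Oc2c(O[Si](C(C)C)(C(C)C)C(C)C)cc(C(=O)C3CC3)cc2O[Si](C(C)C)(C(C)C)C(C)C)c1
F3 | step 11 | zinc bromide (Z)-enolate of F4 | CC(C)[Si](C(C)C)(C(C)C)Oc1cc(CCCCCC=C)cc(Oc2c(O[Si](C(C)C)(C(C)C)C(C)C)cc(/C(O[Zn]Br)=C/CCCCCC=C)cc2O[Si](C(C)C)(C(C)C)C(C)C)c1
F4 | step 11 | 1-{4-[3-(hept-6-en-1-yl)-5-(triisopropylsilyloxy)phenoxy]-3,5-bis(triisopropylsilyloxy)phenyl}non-8-en-1-one | CC(C)[Si](C(C)C)(C(C)C)Oc1cc(CCCCCC=C)cc(Oc2c(O[Si](C(C)C)(C(C)C)C(C)C)cc(C(=O)CCCCCCC=C)cc2O[Si](C(C)C)(C(C)C)C(C)C)c1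
F0 | step 1 | none | none
F5 | step 10 | (E)-1-bromo-10-iododec-4-ene | BrCCC/C=C/CCCCCI
F6 | step 10 | [(E)-10-bromodec-6-en-1-yl]zinc iodide | BrCCC/C=C/CCCCC[Zn]I
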